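**Plan**

- Cuts: C4=O is traced back to C4–OMe and C3–OH to C3–B. Ring C is then cut at C3–C4 and O1–C2, and the C6–prenyl bond is traced back to an O5–C(CH3)2C≡CH ether.
- Enabling feature: ring C consists of O1–C8a–C4a–C4, which is an ortho-hydroxybenzaldehyde of ring A, plus C2=C3, which is a ring B styrene. The 3-OH sits on the former β-carbon of that styrene, where a boryl group can stand in for it.
- Forward order: rings A and B come from two benzaldehydes. Ring C closes in one hetero-[4+2] between the aldehyde-derived 4-methoxy ortho-quinone methide and the (E)-styrylboronate. Then B→OH, C4 ether→ketone, semihydrogenation and Claisen shift of the O5 side chain to C6, and desilylation.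
- Stereochemistry: the 2,3-trans relationship is copied from the (E)-alkene, the absolute configuration comes from a chiral phosphoric acid, C3–B becomes C3–O with retention, and C4 is erased on oxidation.
- The O5 tert-propargyl ether serves twice. It blocks the second ortho oxygen during the cycloaddition, so only one ring closure is possible and no prenyl alkene meets the cation or DDQ. It is also the masked prenyl group.

Key step: step 5

Assumption: one enantiomer of the acid is taken to deliver the (2S,3S)-boronate; that enantiomer is chosen by trial.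
Assumption: the cycloadduct and the derived 3-ol are drawn as the 3,4-trans epimers; either C4 epimer serves, because both converge at the ketone.

**Route**

Step 1
Reactants: 1 2,4,6-trihydroxybenzaldehyde
Product: 2 2,6-dihydroxy-4-methoxybenzaldehyde
Conditions: Me2SO4 (1.0 equiv), K2CO3 (1.0 equiv), acetone, rt
Reagents that add atoms: dimethyl sulfate, COS(=O)(=O)OC
Why: Williamson etherification with one equivalent of weak base; the 4-OH is para to the formyl group and is the only hydroxyl not hydrogen-bonded to it, so it is the most acidic and should be methylated ahead of the two ortho hydroxyls.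

Step 2
Reactants: 2 2,6-dihydroxy-4-methoxybenzaldehyde; 3 3-chloro-3-methylbut-1-yne
Product: 4 2-hydroxy-4-methoxy-6-[(2-methylbut-3-yn-2-yl)oxy]benzaldehyde
Conditions: 3 (1.1 equiv), DBU, CuCl2·2H2O (cat.), MeCN, 0 °C
Reagents that add atoms: none
Why: Copper-catalysed propargylic substitution of the tertiary chloride by the phenoxide; the two hydroxyls of 2 are equivalent, and once one is etherified the other is locked in a hydrogen bond to the formyl group, so the mono-ether should dominate at 0 °C, well below the onset of a propargyl Claisen rearrangement.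

Step 3
Reactants: 5 isovanillin (3-hydroxy-4-methoxybenzaldehyde)
Product: 6 4-methoxy-3-(triisopropylsilyloxy)benzaldehyde
Conditions: iPr3SiCl, imidazole, DMF, rt
Reagents that add atoms: chlorotriisopropylsilane, CC(C)[Si](Cl)(C(C)C)C(C)C
Why: Standard silylation of a phenol; the triisopropylsilyl ether is chosen because it should withstand the lithium amide of step 4, the acid of step 5, the basic perborate of step 6 and DDQ, yet falls to buffered fluoride at the end.

Step 4
Reactants: 6 4-methoxy-3-(triisopropylsilyloxy)benzaldehyde; 7 bis(4,4,5,5-tetramethyl-1,3,2-dioxaborolan-2-yl)methane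
Product: 9 (E)-2-{2-[4-methoxy-3-(triisopropylsilyloxy)phenyl]ethenyl}-4,4,5,5-tetramethyl-1,3,2-dioxaborolane, via lithiated diborylmethane 8 (not isolated)
Conditions: 7, lithium 2,2,6,6-tetramethylpiperidide, THF, 0 °C; then 6, –78 °C → rt; H2O
Reagents that add atoms: none
Why: Boron-Wittig olefination; the diboryl carbanion 8 adds to the aldehyde and the β-boryl alkoxide loses lithium borate by syn elimination from the less hindered conformer, which should give the (E)-alkenyl boronate.

Step 5
Reactants: 4 2-hydroxy-4-methoxy-6-[(2-methylbut-3-yn-2-yl)oxy]benzaldehyde; 9 (E)-styryl pinacol boronate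
Product: 12 (2S,3S,4S)-2-[4-methoxy-3-(triisopropylsilyloxy)phenyl]-4,7-dimethoxy-5-[(2-methylbut-3-yn-2-yl)oxy]-3-(4,4,5,5-tetramethyl-1,3,2-dioxaborolan-2-yl)chromane, via dimethyl acetal 10 (not isolated), via methoxy quinone methide 11 (not isolated)
Conditions: 9 (1.5 equiv), HC(OMe)3 (1.5 equiv), 3,3'-bis(2,4,6-triisopropylphenyl)-1,1'-binaphthyl-2,2'-diyl hydrogen phosphate (10 mol%, the enantiomer that gives 2S,3S), 5 Å MS, toluene, –20 °C; Et3N quench
Reagents that add atoms: trimethyl orthoformate, COC(OC)OC
Why: Proposed new method: the acid converts 4 with the orthoformate into acetal 10, which loses methanol to the 4-methoxy ortho-quinone methide 11 (its protonated form is an oxocarbenium ion held by the chiral phosphate through the ring A oxygen); the boron-bearing carbon of 9 bonds to C4 because positive charge then builds up on the carbon carrying the para-methoxyaryl group, and O1 collapses onto that carbon, so C3–C4 and O1–C2 form in one concerted but asynchronous inverse-demand hetero-[4+2] that closes ring C as a six-membered cycloadduct. The closest known reactions are the acid-promoted condensation of salicylaldehydes, orthoformates and styrenes to 2-aryl-4-alkoxychromans and the chiral phosphoric acid catalysed [4+2] of ortho-quinone methides with styrenes; what is new is a β-boryl styrene as the two-carbon partner. Suprafacial addition to the (E)-alkene should place the aryl group at C2 and boron at C3 trans, the phosphate bound to the quinone methide selects the alkene face and thereby the absolute configuration (2S,3S in 12, which becomes 2R,3S once oxygen replaces boron), and C4 is expected trans to boron but is of no consequence. The step needs ring closure to outrun loss of boron from the β-boryl benzylic cation and transfer of the styryl group through boron; the weakly Lewis acidic pinacol ester and the phenolic oxygen held next to the cation are meant to secure this, and the other ortho oxygen is etherified so that only one regiochemistry of closure exists.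

Step 6
Reactants: 12 3-boryl-4-methoxyflavan
Product: 13 (2R,3S,4R)-2-[4-methoxy-3-(triisopropylsilyloxy)phenyl]-4,7-dimethoxy-5-[(2-methylbut-3-yn-2-yl)oxy]chroman-3-ol
Conditions: NaBO3·4H2O, THF/H2O, 0 °C → rt
Reagents that add atoms: sodium perborate, [Na+].[O-]OB=O
Why: Perborate oxidation of an alkyl boronate; hydroperoxide adds to boron and C3 migrates from boron to oxygen with retention, which should give the 3-OH trans to the 2-aryl group, while the mildly basic medium spares the acid-labile 4-methoxy group and the aryl silyl ether.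

Step 7
Reactants: 13 4-methoxyflavan-3-ol
Product: 14 (2R,3R)-3-hydroxy-7-methoxy-2-[4-methoxy-3-(triisopropylsilyloxy)phenyl]-5-[(2-methylbut-3-yn-2-yl)oxy]chroman-4-one
Conditions: DDQ (1.3 equiv), CH2Cl2/pH 7 phosphate buffer, 0 °C → rt
Reagents that add atoms: water, O
Why: DDQ oxidation of an electron-rich benzylic ether, as in the oxidative cleavage of p-methoxybenzyl ethers and the DDQ functionalisation of C4 in flavan-3-ols; hydride is abstracted from C4, which is benzylic to the trioxygenated ring A and carries the methoxy group, water adds to the oxocarbenium ion and methanol is lost to leave the C4 ketone, while C2–H on the less electron-rich ring B side and the C2 and C3 centres should stay untouched in the buffered medium.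

Step 8
Reactants: 14 5-O-(dimethylpropargyl) dihydroflavonol
Product: 15 (2R,3R)-3-hydroxy-7-methoxy-2-[4-methoxy-3-(triisopropylsilyloxy)phenyl]-5-[(2-methylbut-3-en-2-yl)oxy]chroman-4-one
Conditions: H2 (1 atm), Pd/CaCO3 poisoned with Pb(OAc)2, quinoline, EtOAc, rt
Reagents that add atoms: none
Why: Lindlar semihydrogenation stops the terminal alkyne at the alkene; the poisoned catalyst should not touch the aryl ketone, the benzylic C2–O bond or the silyl ether.

Step 9
Reactants: 15 5-O-(1,1-dimethylallyl) dihydroflavonol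
Product: 16 (2R,3R)-3,5-dihydroxy-7-methoxy-2-[4-methoxy-3-(triisopropylsilyloxy)phenyl]-6-(3-methylbut-2-en-1-yl)chroman-4-one
Conditions: degassed toluene, 110 °C
Reagents that add atoms: none
Why: Aromatic Claisen rearrangement of a 1,1-dimethylallyl aryl ether, which proceeds near 100 °C; the [3,3] shift delivers the allyl terminus to C6, the only free ortho position of O5 because C4a is blocked, and rearomatisation gives the 6-prenyl phenol hydrogen-bonded to the C4 carbonyl without touching a stereocentre.

Step 10
Reactants: 16 3'-O-silyl target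
Product: 17 (2R,3R)-3,5-dihydroxy-2-(3-hydroxy-4-methoxyphenyl)-7-methoxy-6-(3-methylbut-2-en-1-yl)chroman-4-one (CNP0146895.1)
Conditions: Bu4NF, AcOH (1:1), THF, 0 °C
Reagents that add atoms: none
Why: Fluoride cleavage of the aryl silyl ether; the acetic acid buffer keeps the medium from turning basic, so the dihydroflavonol should neither open by retro-oxa-Michael reaction nor epimerise at C2 and C3, and the prenyl group is not exposed to strong acid.

**Compound list**

1 | 2,4,6-trihydroxybenzaldehyde | O=Cc1c(O)cc(O)cc1O | starting material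
2 | 2,6-dihydroxy-4-methoxybenzaldehyde | COc1cc(O)c(C=O)c(O)c1 | intermediate
3 | 3-chloro-3-methylbut-1-yne | CC(C)(Cl)C#C | starting material
4 | 2-hydroxy-4-methoxy-6-[(2-methylbut-3-yn-2-yl)oxy]benzaldehyde | COc1cc(O)c(C=O)c(OC(C)(C)C#C)c1 | intermediate
5 | isovanillin (3-hydroxy-4-methoxybenzaldehyde) | COc1ccc(C=O)cc1O | starting material
6 | 4-methoxy-3-(triisopropylsilyloxy)benzaldehyde | COc1ccc(C=O)cc1O[Si](C(C)C)(C(C)C)C(C)C | intermediate
7 | bis(4,4,5,5-tetramethyl-1,3,2-dioxaborolan-2-yl)methane | CC1(C)OB(CB2OC(C)(C)C(C)(C)O2)OC1(C)C | starting material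
8 | [bis(4,4,5,5-tetramethyl-1,3,2-dioxaborolan-2-yl)methyl]lithium | [Li]C(B1OC(C)(C)C(C)(C)O1)B1OC(C)(C)C(C)(C)O1 | intermediate
9 | (E)-2-{2-[4-methoxy-3-(triisopropylsilyloxy)phenyl]ethenyl}-4,4,5,5-tetramethyl-1,3,2-dioxaborolane | COc1ccc(/C=C/B2OC(C)(C)C(C)(C)O2)cc1O[Si](C(C)C)(C(C)C)C(C)C | intermediate
10 | 2-(dimethoxymethyl)-5-methoxy-3-[(2-methylbut-3-yn-2-yl)oxy]phenol | COc1cc(O)c(C(OC)OC)c(OC(C)(C)C#C)c1 | intermediate
11 | 3-methoxy-6-(methoxymethylidene)-5-[(2-methylbut-3-yn-2-yl)oxy]cyclohexa-2,4-dien-1-one (alkene geometry not fixed) | COC=C1C(=O)C=C(OC)C=C1OC(C)(C)C#C | intermediate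
12 | (2S,3S,4S)-2-[4-methoxy-3-(triisopropylsilyloxy)phenyl]-4,7-dimethoxy-5-[(2-methylbut-3-yn-2-yl)oxy]-3-(4,4,5,5-tetramethyl-1,3,2-dioxaborolan-2-yl)chromane | COc1ccc([C@H]2Oc3cc(OC)cc(OC(C)(C)C#C)c3[C@@H](OC)[C@@H]2B4OC(C)(C)C(C)(C)O4)cc1O[Si](C(C)C)(C(C)C)C(C)C | intermediate
13 | (2R,3S,4R)-2-[4-methoxy-3-(triisopropylsilyloxy)phenyl]-4,7-dimethoxy-5-[(2-methylbut-3-yn-2-yl)oxy]chroman-3-ol | COc1ccc([C@H]2Oc3cc(OC)cc(OC(C)(C)C#C)c3[C@@H](OC)[C@@H]2O)cc1O[Si](C(C)C)(C(C)C)C(C)C | intermediate
14 | (2R,3R)-3-hydroxy-7-methoxy-2-[4-methoxy-3-(triisopropylsilyloxy)phenyl]-5-[(2-methylbut-3-yn-2-yl)oxy]chroman-4-one | COc1ccc([C@H]2Oc3cc(OC)cc(OC(C)(C)C#C)c3C(=O)[C@@H]2O)cc1O[Si](C(C)C)(C(C)C)C(C)C | intermediate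
15 | (2R,3R)-3-hydroxy-7-methoxy-2-[4-methoxy-3-(triisopropylsilyloxy)phenyl]-5-[(2-methylbut-3-en-2-yl)oxy]chroman-4-one | COc1ccc([C@H]2Oc3cc(OC)cc(OC(C)(C)C=C)c3C(=O)[C@@H]2O)cc1O[Si](C(C)C)(C(C)C)C(C)C | intermediate
16 | (2R,3R)-3,5-dihydroxy-7-methoxy-2-[4-methoxy-3-(triisopropylsilyloxy)phenyl]-6-(3-methylbut-2-en-1-yl)chroman-4-one | COc1ccc([C@H]2Oc3cc(OC)c(CC=C(C)C)c(O)c3C(=O)[C@@H]2O)cc1O[Si](C(C)C)(C(C)C)C(C)C | intermediate
17 | (2R,3R)-3,5-dihydroxy-2-(3-hydroxy-4-methoxyphenyl)-7-methoxy-6-(3-methylbut-2-en-1-yl)chroman-4-one | COc1ccc([C@H]2Oc3cc(OC)c(CC=C(C)C)c(O)c3C(=O)[C@@H]2O)cc1O | target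

**Step count and risks**

Total: 10 steps. Longest linear sequence: 8 steps (steps 1, 2 and 5–10, or equally steps 3, 4 and 5–10).

Step 5 (cycloaddition with the boryl styrene). After the C3–C4 bond has formed, the β-boryl benzylic cation may lose boron and give a flav-3-ene instead of closing. The boronate may also hand over its styryl group through boron in a Petasis-type substitution, or the less nucleophilic alkene may let the quinone methide react with itself. The fallback uses the boron-free cycloaddition and brings in the 3-OH afterwards. Aldehyde 6 is methylenated (Ph3P=CH2, THF) to 4-methoxy-3-(triisopropylsilyloxy)styrene F1. Aldehyde 4, F1 and trimethyl orthoformate are condensed under the same chiral acid, of the enantiomeric series that gives 2S, to the (2S,4S)-4-methoxyflavan F2; both the acid-promoted aldehyde/orthoformate/styrene condensation and chiral-acid control of quinone methide–styrene cycloadditions are established. DDQ in buffered wet CH2Cl2 then oxidises C4 to the (2S)-flavanone F3. LiN(SiMe3)2 with Me3SiCl present at –78 °C, to outpace ring opening of the enolate, gives the trimethylsilyl enol ether F4. Rubottom oxidation (dimethyldioxirane, acetone, then dilute citric acid) places the 3-OH anti to the 2-aryl group, which is compound 14, where the route is rejoined.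

Step 7 (DDQ oxidation of the C4 ether). Hydride abstraction may also occur at C2 on the ring B side, the product may be oxidised further, or acid released from the reagent may ionise C4 and trigger a hydride shift from C3. The fallback separates ionisation from oxidation. The 3-OH of 13 is silylated (tBuMe2SiCl, imidazole, DMF) to the 3-O-silyl 4-methoxyflavan F5. Mild aqueous solvolysis (pyridinium p-toluenesulfonate, acetone/H2O, 0 °C) exchanges the labile 4-methoxy group for hydroxyl and gives the flavan-4-ol F6. Dess–Martin periodinane (NaHCO3, CH2Cl2) gives the 3-O-silyl ketone F7. Dilute HCl in MeOH removes the alkyl silyl ether while leaving the aryl triisopropylsilyl ether, which returns the route to 14.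

Step 4 (boron-Wittig olefination). The β-boryl alkoxide may fail to eliminate cleanly, or the (E)-geometry may be eroded; any (Z)-alkene would be carried into the 2,3-cis series in step 5. The fallback builds the alkene by syn hydroboration. Aldehyde 6 is homologated by the Colvin rearrangement (Me3SiCHN2, LiN(iPr)2, THF, –78 °C → rt) to 4-ethynyl-1-methoxy-2-(triisopropylsilyloxy)benzene F8. Hydroboration with pinacolborane (Cp2Zr(H)Cl cat., Et3N cat., 60 °C) adds H and B syn and anti-Markovnikov, which gives only the (E)-boronate 9.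

**Further compounds**

F1 | step 5 | 4-methoxy-3-(triisopropylsilyloxy)styrene | C=Cc1ccc(OC)c(O[Si](C(C)C)(C(C)C)C(C)C)c1
F2 | step 5 | (2S,4S)-2-[4-methoxy-3-(triisopropylsilyloxy)phenyl]-4,7-dimethoxy-5-[(2-methylbut-3-yn-2-yl)oxy]chromane | COc1ccc([C@H]2Oc3cc(OC)cc(OC(C)(C)C#C)c3[C@@H](OC)C2)cc1O[Si](C(C)C)(C(C)C)C(C)C
F3 | step 5 | (2S)-7-methoxy-2-[4-methoxy-3-(triisopropylsilyloxy)phenyl]-5-[(2-methylbut-3-yn-2-yl)oxy]chroman-4-one | COc1ccc([C@H]2Oc3cc(OC)cc(OC(C)(C)C#C)c3C(=O)C2)cc1O[Si](C(C)C)(C(C)C)C(C)C
F4 | step 5 | (2S)-7-methoxy-2-[4-methoxy-3-(triisopropylsilyloxy)phenyl]-5-[(2-methylbut-3-yn-2-yl)oxy]-4-(trimethylsilyloxy)-2H-chromene | COc1ccc([C@H]2Oc3cc(OC)cc(OC(C)(C)C#C)c3C(O[Si](C)(C)C)=C2)cc1O[Si](C(C)C)(C(C)C)C(C)C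
F5 | step 7 | (2R,3S,4R)-3-(tert-butyldimethylsilyloxy)-2-[4-methoxy-3-(triisopropylsilyloxy)phenyl]-4,7-dimethoxy-5-[(2-methylbut-3-yn-2-yl)oxy]chromane | COc1ccc([C@H]2Oc3cc(OC)cc(OC(C)(C)C#C)c3[C@@H](OC)[C@@H]2O[Si](C)(C)C(C)(C)C)cc1O[Si](C(C)C)(C(C)C)C(C)C
F6 | step 7 | (2R,3S,4R)-3-(tert-butyldimethylsilyloxy)-7-methoxy-2-[4-methoxy-3-(triisopropylsilyloxy)phenyl]-5-[(2-methylbut-3-yn-2-yl)oxy]chroman-4-ol | COc1ccc([C@H]2Oc3cc(OC)cc(OC(C)(C)C#C)c3[C@@H](O)[C@@H]2O[Si](C)(C)C(C)(C)C)cc1O[Si](C(C)C)(C(C)C)C(C)C
F7 | step 7 | (2R,3R)-3-(tert-butyldimethylsilyloxy)-7-methoxy-2-[4-methoxy-3-(triisopropylsilyloxy)phenyl]-5-[(2-methylbut-3-yn-2-yl)oxy]chroman-4-one | COc1ccc([C@H]2Oc3cc(OC)cc(OC(C)(C)C#C)c3C(=O)[C@@H]2O[Si](C)(C)C(C)(C)C)cc1O[Si](C(C)C)(C(C)C)C(C)C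
F8 | step 4 | 4-ethynyl-1-methoxy-2-(triisopropylsilyloxy)benzene | C#Cc1ccc(OC)c(O[Si](C(C)C)(C(C)C)C(C)C)c1
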